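**Retrosynthetic overview**

1. Locants: C1 = CH bearing ring A (4‑oxygenated phenyl), C2 = CH bearing ring B (3,5‑dioxygenated phenyl), C3 = CH bearing C8 (ring C on C8), C3a/C7a = fusion carbons of resorcinol ring D (C3a on C3, C7a on C1). Target ⇐ hexabenzyl carbinol ⇐ C8 ketone (C8–H by CBS reduction; benzyl ethers removed last).
2. Indane ring C1–C2–C3–C3a–C7a ⇐ cyclopropane C1–C2–C3 carrying ring D and the aroyl group on C3: Lewis‑acid ring expansion by two atoms, C3a and C7a being inserted into the C1–C3 bond. Only C2 has to be made enantioselectively; C1 and C3 are set in the same step.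
3. Enabling feature: the C1–C3 bond is push–pull (the para‑oxygen of ring A stabilises a cation at C1; the C8 carbonyl on C3 takes the electron pair as an enolate), and C3 carries ring D, whose C7a is ortho/para to its two oxygens and at five‑ring distance from C1.
4. Cyclopropane ⇐ α‑aryl chalcone (C3=C1 alkene) + chiral sulfonium benzylide (ylide carbon = C2); chalcone ⇐ deoxybenzoin + 4‑(benzyloxy)benzaldehyde; deoxybenzoin ⇐ benzylzinc reagent + aroyl chloride.
5. Ring order: rings A–D are bought as benzyl‑protected arenes; cyclopropane (step 4), then indane by ring expansion (step 5); no other ring is made.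

Key step: step 5

Assumption: (2R,5R)‑2,5‑dimethylthiolane is taken as purchasable and its benzylide is assumed to transfer the ylide carbon with the facial sense that gives the (2R)‑cyclopropane; should the antipode form, the (2S,5S)‑sulfide is used.

**Route**

Step 1
Reactants: 1 3,5‑bis(benzyloxy)benzyl bromide; 2 4‑(benzyloxy)benzoyl chloride
Product: 4 1‑[4‑(benzyloxy)phenyl]‑2‑[3,5‑bis(benzyloxy)phenyl]ethan‑1‑one, via benzylzinc bromide 3 (not isolated)
Conditions: Zn dust (1.5 equiv), LiCl, THF, 0 °C; then 2, Pd(PPh3)4 (2 mol %), 0 °C → rt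
Reagents that add atoms: none
Why: Zinc inserts into the benzylic C–Br bond and the benzylzinc halide undergoes Pd‑catalysed Negishi acylation, which stops at the ketone and leaves the aryl benzyl ethers untouched.

Step 2
Reactants: 4 1‑[4‑(benzyloxy)phenyl]‑2‑[3,5‑bis(benzyloxy)phenyl]ethan‑1‑one; 5 4‑(benzyloxy)benzaldehyde
Product: 6 (E)‑1,3‑bis[4‑(benzyloxy)phenyl]‑2‑[3,5‑bis(benzyloxy)phenyl]prop‑2‑en‑1‑one
Conditions: piperidine (0.3 equiv), AcOH (0.3 equiv), toluene, reflux, Dean–Stark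
Reagents that add atoms: none
Why: Knoevenagel‑type aldol condensation of the doubly activated benzylic methylene with a non‑enolisable aldehyde, driven by azeotropic removal of water, should give the α‑aryl chalcone (E isomer expected; the alkene geometry has no consequence later).

Step 3
Reactants: 1 3,5‑bis(benzyloxy)benzyl bromide; 7 (2R,5R)‑2,5‑dimethylthiolane
Product: 8 (2R,5R)‑1‑[3,5‑bis(benzyloxy)benzyl]‑2,5‑dimethylthiolan‑1‑ium trifluoromethanesulfonate
Conditions: LiOTf (2 equiv), CH2Cl2/H2O (1:1), rt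
Reagents that add atoms: lithium trifluoromethanesulfonate, [Li+].[O-]S(=O)(=O)C(F)(F)F
Why: SN2 S‑alkylation of the thioether by the benzylic bromide, pulled forward by bromide/triflate exchange; the C2‑symmetric sulfide can give only one sulfonium salt.

Step 4
Reactants: 6 (E)‑1,3‑bis[4‑(benzyloxy)phenyl]‑2‑[3,5‑bis(benzyloxy)phenyl]prop‑2‑en‑1‑one; 8 (2R,5R)‑1‑[3,5‑bis(benzyloxy)benzyl]‑2,5‑dimethylthiolan‑1‑ium trifluoromethanesulfonate
Product: 10 [4‑(benzyloxy)phenyl]{(1R,2R,3R)‑1,2‑bis[3,5‑bis(benzyloxy)phenyl]‑3‑[4‑(benzyloxy)phenyl]cyclopropyl}methanone, via sulfonium ylide 9 (not isolated)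
Conditions: KHMDS (1.1 equiv) added to 8 + 6, THF, −78 → −20 °C
Reagents that add atoms: none
Why: Corey–Chaykovsky‑type Michael‑initiated ring closure (conjugate addition of ylide 9 to the β‑carbon C1, then 3‑exo‑tet displacement of the sulfide by the enolate carbon C3), in which the ylide carbon becomes C2 and its configuration is fixed by the flanking methyl groups of the C2‑symmetric thiolane; the C1/C3 arrangement drawn is the expected major one (ring A cis to ring D, ring B trans to ring A), and any C1/C3 epimers are carried on because step 5 erases both centres.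

Step 5
Reactants: 10 [4‑(benzyloxy)phenyl]{(1R,2R,3R)‑1,2‑bis[3,5‑bis(benzyloxy)phenyl]‑3‑[4‑(benzyloxy)phenyl]cyclopropyl}methanone
Product: 12 [4‑(benzyloxy)phenyl]{(1R,2S,3R)‑4,6‑bis(benzyloxy)‑2‑[3,5‑bis(benzyloxy)phenyl]‑3‑[4‑(benzyloxy)phenyl]‑2,3‑dihydro‑1H‑inden‑1‑yl}methanone, via ring‑opened zwitterion 11 (not isolated)
Conditions: Sc(OTf)3 (10 mol %), CH2Cl2 (0.02 M), −20 °C → rt; then DBU (0.2 equiv), rt
Reagents that add atoms: none
Why: Proposed new method: Sc(III) on the C8 carbonyl heterolyses the strained push–pull C1–C3 bond to zwitterion 11 (4‑benzyloxybenzyl cation at C1, aryl‑conjugated scandium enolate at C3), the ionisation known from Lewis‑acid ring opening of donor–acceptor cyclopropanes (arene alkylation, (3+2) annulation, Cloke–Wilson rearrangement); closure back to 10 or through oxygen to the dihydrofuran is reversible. Ring D, carried by C3, then alkylates the C1 cation through C7a in an irreversible five‑membered Friedel–Crafts closure (endo with respect to the C3a–C7a arene bond) that forms C1–C7a, so that C3a and C7a are inserted into the former C1–C3 bond and the three‑membered ring becomes the five‑membered ring, an aryl counterpart of the vinylcyclopropane–cyclopentene rearrangement whose closure step matches benzyl‑cation cyclisations to 1‑arylindanes. Loss of the C7a proton and C‑protonation of the enol complete the isomerisation. C2 is not touched and controls both new centres: at C1 ring A takes the face anti to ring B in the envelope transition state (1,2‑trans), and at C3 the aroyl group settles anti to ring B by enol/enolate equilibration (Sc(III), then DBU), so every C1/C3 diastereomer of 10 should give the all‑trans (1R,2S,3R) ketone. The step needs C1–C3 rather than C2–C3 cleavage, secured by the para‑oxygen of ring A (ring B has only meta oxygens); closure by ring D, secured because ring B could only form a four‑membered ring and ring C is deactivated by the carbonyl and would give a six‑membered ring; and cyclisation faster than loss of H‑2 from the cation, favoured by low temperature, dilution and a non‑basic medium.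

Step 6
Reactants: 12 [4‑(benzyloxy)phenyl]{(1R,2S,3R)‑4,6‑bis(benzyloxy)‑2‑[3,5‑bis(benzyloxy)phenyl]‑3‑[4‑(benzyloxy)phenyl]‑2,3‑dihydro‑1H‑inden‑1‑yl}methanone
Product: 13 (R)‑[4‑(benzyloxy)phenyl]{(1R,2S,3R)‑4,6‑bis(benzyloxy)‑2‑[3,5‑bis(benzyloxy)phenyl]‑3‑[4‑(benzyloxy)phenyl]‑2,3‑dihydro‑1H‑inden‑1‑yl}methanol
Conditions: 2‑methyl‑CBS‑oxazaborolidine (0.5 equiv, enantiomer chosen for the (R)‑carbinol), BH3·SMe2 (1.5 equiv), THF, −20 → 0 °C; MeOH quench
Reagents that add atoms: none
Why: Corey–Bakshi–Shibata reduction with the chosen catalyst enantiomer (ring C as the large group) should deliver hydride to the face that gives the (R)‑carbinol, which is also the Felkin–Anh face (attack anti to the C3–C3a bond, past H‑2), so reagent and substrate control are expected to reinforce each other.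

Step 7
Reactants: 13 (R)‑[4‑(benzyloxy)phenyl]{(1R,2S,3R)‑4,6‑bis(benzyloxy)‑2‑[3,5‑bis(benzyloxy)phenyl]‑3‑[4‑(benzyloxy)phenyl]‑2,3‑dihydro‑1H‑inden‑1‑yl}methanol
Product: 14 (1R,2S,3R)‑2‑(3,5‑dihydroxyphenyl)‑1‑[(R)‑hydroxy(4‑hydroxyphenyl)methyl]‑3‑(4‑hydroxyphenyl)‑2,3‑dihydro‑1H‑indene‑4,6‑diol
Conditions: H2 (1 atm), 10 % Pd/C, EtOAc/MeOH, rt, neutral, stopped at full debenzylation
Reagents that add atoms: none
Why: Hydrogenolysis of the six aryl benzyl ethers under neutral conditions should be much faster than cleavage of the hindered secondary benzylic C8–OH, and no stereocentre is touched.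

**Compound list**

1 | 3,5‑bis(benzyloxy)benzyl bromide | BrCc1cc(OCc2ccccc2)cc(OCc2ccccc2)c1 | starting material
2 | 4‑(benzyloxy)benzoyl chloride | O=C(Cl)c1ccc(OCc2ccccc2)cc1 | starting material
3 | [3,5‑bis(benzyloxy)benzyl]zinc bromide | Br[Zn]Cc1cc(OCc2ccccc2)cc(OCc2ccccc2)c1 | intermediate
4 | 1‑[4‑(benzyloxy)phenyl]‑2‑[3,5‑bis(benzyloxy)phenyl]ethan‑1‑one | O=C(Cc1cc(OCc2ccccc2)cc(OCc2ccccc2)c1)c1ccc(OCc2ccccc2)cc1 | intermediate
5 | 4‑(benzyloxy)benzaldehyde | O=Cc1ccc(OCc2ccccc2)cc1 | starting material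
6 | (E)‑1,3‑bis[4‑(benzyloxy)phenyl]‑2‑[3,5‑bis(benzyloxy)phenyl]prop‑2‑en‑1‑one | O=C(c1ccc(OCc2ccccc2)cc1)/C(c1cc(OCc2ccccc2)cc(OCc2ccccc2)c1)=C/c1ccc(OCc2ccccc2)cc1 | intermediate
7 | (2R,5R)‑2,5‑dimethylthiolane | C[C@@H]1CC[C@@H](C)S1 | starting material
8 | (2R,5R)‑1‑[3,5‑bis(benzyloxy)benzyl]‑2,5‑dimethylthiolan‑1‑ium trifluoromethanesulfonate | C[C@@H]1CC[C@@H](C)[S+]1Cc1cc(OCc2ccccc2)cc(OCc2ccccc2)c1.[O-]S(=O)(=O)C(F)(F)F | intermediate
9 | [3,5‑bis(benzyloxy)phenyl][(2R,5R)‑2,5‑dimethylthiolan‑1‑ium‑1‑yl]methanide (sulfonium ylide) | C[C@@H]1CC[C@@H](C)[S+]1[CH-]c1cc(OCc2ccccc2)cc(OCc2ccccc2)c1 | intermediate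
10 | [4‑(benzyloxy)phenyl]{(1R,2R,3R)‑1,2‑bis[3,5‑bis(benzyloxy)phenyl]‑3‑[4‑(benzyloxy)phenyl]cyclopropyl}methanone | O=C(c1ccc(OCc2ccccc2)cc1)[C@@]1(c2cc(OCc3ccccc3)cc(OCc3ccccc3)c2)[C@@H](c2cc(OCc3ccccc3)cc(OCc3ccccc3)c2)[C@@H]1c1ccc(OCc2ccccc2)cc1 | intermediate
11 | ring‑opened zwitterion (enolate at C3/C8, 4‑benzyloxybenzyl cation at C1; drawn without scandium) | [O-]C(c1ccc(OCc2ccccc2)cc1)=C(c1cc(OCc2ccccc2)cc(OCc2ccccc2)c1)[C@@H](c1cc(OCc2ccccc2)cc(OCc2ccccc2)c1)[CH+]c1ccc(OCc2ccccc2)cc1 | intermediate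
12 | [4‑(benzyloxy)phenyl]{(1R,2S,3R)‑4,6‑bis(benzyloxy)‑2‑[3,5‑bis(benzyloxy)phenyl]‑3‑[4‑(benzyloxy)phenyl]‑2,3‑dihydro‑1H‑inden‑1‑yl}methanone | c1ccccc1COc1ccc([C@@H]2c3c(OCc4ccccc4)cc(OCc4ccccc4)cc3[C@H](C(=O)c3ccc(OCc4ccccc4)cc3)[C@H]2c2cc(OCc3ccccc3)cc(OCc3ccccc3)c2)cc1 | intermediate
13 | (R)‑[4‑(benzyloxy)phenyl]{(1R,2S,3R)‑4,6‑bis(benzyloxy)‑2‑[3,5‑bis(benzyloxy)phenyl]‑3‑[4‑(benzyloxy)phenyl]‑2,3‑dihydro‑1H‑inden‑1‑yl}methanol | c1ccccc1COc1ccc([C@@H]2c3c(OCc4ccccc4)cc(OCc4ccccc4)cc3[C@H]([C@@H](O)c3ccc(OCc4ccccc4)cc3)[C@H]2c2cc(OCc3ccccc3)cc(OCc3ccccc3)c2)cc1 | intermediate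
14 | (1R,2S,3R)‑2‑(3,5‑dihydroxyphenyl)‑1‑[(R)‑hydroxy(4‑hydroxyphenyl)methyl]‑3‑(4‑hydroxyphenyl)‑2,3‑dihydro‑1H‑indene‑4,6‑diol | Oc1ccc([C@@H]2c3c(O)cc(O)cc3[C@H]([C@@H](O)c3ccc(O)cc3)[C@H]2c2cc(O)cc(O)c2)cc1 | target

**Step count and risks**

Total step count: 7. Longest linear sequence: 6 steps (steps 1, 2, 4, 5, 6, 7 from bromide 1; step 3 is a one‑step branch).

Steps most likely to fail:

1. Step 5 (proposed new method). The zwitterion may only shuttle between the cyclopropane and the dihydrofuran (closure through oxygen) without the C–C closure, because C3 is sp2 in the enolate; or the C1 cation may lose H‑2 faster than it cyclises, which would erode the stored C2 configuration. The fallback uncouples ring opening from C–C closure with known reactions. Setting out from 10, Lewis‑acid‑catalysed methanolysis (Yb(OTf)3, MeOH/CH2Cl2; nucleophilic ring opening of a donor–acceptor cyclopropane at the donor carbon) should give the γ‑methoxy ketone (3S)‑1,4‑bis[4‑(benzyloxy)phenyl]‑2,3‑bis[3,5‑bis(benzyloxy)phenyl]‑4‑methoxybutan‑1‑one F1 as a mixture of epimers at the two flanking carbons, with C3 now sp3 and the C2 centre unchanged. Ionisation of its 4‑alkoxybenzylic methyl ether with BF3·OEt2 in CH2Cl2 at −40 °C, Friedel–Crafts alkylation of ring D (the established closure to 1,2‑trans‑diarylindanes) and the same DBU equilibration at C3 bring the material back to the route at ketone 12.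

2. Step 4. Betaine formation with the stabilised deoxybenzoin‑type enolate may be reversible, and Michael addition to the hindered, electron‑rich enone may be slow, so facial control at the ylide carbon or conversion may be poor. The fallback gives up asymmetric cyclopropanation and moves the resolution to the reduction. Setting out from 1 and 6, the achiral and less hindered 1‑[3,5‑bis(benzyloxy)benzyl]thiolan‑1‑ium triflate F2 (tetrahydrothiophene, LiOTf) is deprotonated with KHMDS in the presence of 6 to give the racemic cyclopropane, that is 10 together with its (1S,2S,3S)‑enantiomer F3. The conditions of step 5 then give racemic ketone, that is 12 together with the (1S,2R,3S)‑ketone F4. The CBS reduction of step 6 (same catalyst enantiomer) is run as a kinetic resolution to about half conversion: matched 12 should be reduced to 13, while mismatched F4 stays behind as ketone or ends as the diastereomeric (R)‑carbinol of the (1S,2R,3S)‑indane F5, both separable from 13 on silica. The route is rejoined at 13.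

3. Step 7. Once the para‑phenol of ring C is liberated, hydrogenolysis of the benzylic C8–O bond may compete, or the six‑fold debenzylation may stall at partly protected material. The fallback reverses the order of the last two steps so that no benzylic alcohol meets Pd/H2. Setting out from ketone 12, hydrogenolysis (H2, Pd/C, EtOAc/MeOH) should give the hexaphenolic ketone [(1R,2S,3R)‑2‑(3,5‑dihydroxyphenyl)‑4,6‑dihydroxy‑3‑(4‑hydroxyphenyl)‑2,3‑dihydro‑1H‑inden‑1‑yl](4‑hydroxyphenyl)methanone F6, the aryl ketone being inert under these conditions. Reduction with excess NaBH4 in MeOH at 0 °C under Felkin–Anh substrate control (attack anti to the C3–C3a bond) should then arrive directly at 14, with any 8‑epimer removed by reverse‑phase chromatography.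

**Further compounds**

F1 | step 5 | (3S)‑1,4‑bis[4‑(benzyloxy)phenyl]‑2,3‑bis[3,5‑bis(benzyloxy)phenyl]‑4‑methoxybutan‑1‑one (epimer mixture at C2 and C4 of the butanone) | O=C(c1ccc(OCc2ccccc2)cc1)C(c1cc(OCc2ccccc2)cc(OCc2ccccc2)c1)[C@@H](c1cc(OCc2ccccc2)cc(OCc2ccccc2)c1)C(OC)c1ccc(OCc2ccccc2)cc1
F2 | step 4 | 1‑[3,5‑bis(benzyloxy)benzyl]thiolan‑1‑ium trifluoromethanesulfonate | C1CC[S+](C1)Cc1cc(OCc2ccccc2)cc(OCc2ccccc2)c1.[O-]S(=O)(=O)C(F)(F)F
F3 | step 4 | [4‑(benzyloxy)phenyl]{(1S,2S,3S)‑1,2‑bis[3,5‑bis(benzyloxy)phenyl]‑3‑[4‑(benzyloxy)phenyl]cyclopropyl}methanone | O=C(c1ccc(OCc2ccccc2)cc1)[C@]1(c2cc(OCc3ccccc3)cc(OCc3ccccc3)c2)[C@H](c2cc(OCc3ccccc3)cc(OCc3ccccc3)c2)[C@H]1c1ccc(OCc2ccccc2)cc1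
F4 | step 4 | [4‑(benzyloxy)phenyl]{(1S,2R,3S)‑4,6‑bis(benzyloxy)‑2‑[3,5‑bis(benzyloxy)phenyl]‑3‑[4‑(benzyloxy)phenyl]‑2,3‑dihydro‑1H‑inden‑1‑yl}methanone | c1ccccc1COc1ccc([C@H]2c3c(OCc4ccccc4)cc(OCc4ccccc4)cc3[C@@H](C(=O)c3ccc(OCc4ccccc4)cc3)[C@@H]2c2cc(OCc3ccccc3)cc(OCc3ccccc3)c2)cc1
F5 | step 4 | (R)‑[4‑(benzyloxy)phenyl]{(1S,2R,3S)‑4,6‑bis(benzyloxy)‑2‑[3,5‑bis(benzyloxy)phenyl]‑3‑[4‑(benzyloxy)phenyl]‑2,3‑dihydro‑1H‑inden‑1‑yl}methanol | c1ccccc1COc1ccc([C@H]2c3c(OCc4ccccc4)cc(OCc4ccccc4)cc3[C@@H]([C@@H](O)c3ccc(OCc4ccccc4)cc3)[C@@H]2c2cc(OCc3ccccc3)cc(OCc3ccccc3)c2)cc1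
F6 | step 7 | [(1R,2S,3R)‑2‑(3,5‑dihydroxyphenyl)‑4,6‑dihydroxy‑3‑(4‑hydroxyphenyl)‑2,3‑dihydro‑1H‑inden‑1‑yl](4‑hydroxyphenyl)methanone | Oc1ccc([C@@H]2c3c(O)cc(O)cc3[C@H](C(=O)c3ccc(O)cc3)[C@H]2c2cc(O)cc(O)c2)cc1
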